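## Structural features

The target is a daucane: a cyclopentane (C1–C5) trans-fused through the C1–C5 bond to a cycloheptane (C1, C5, C6–C10). The numbering used here is C1 for the methyl-bearing fusion carbon, C2 and C3 for the ring methylenes, C4 for the isopropyl carbinol, C5 for the fusion methine, C6 for the angelate carbinol, C7 for a methylene, C8/C9 for the epoxide (methyl on C8) and C10 for the free carbinol. All seven stereocentres are ring atoms and form two contiguous runs that meet at the ring fusion (C4–C5–C6 and C8–C9–C10–C1). The C6 ester oxygen, the epoxide oxygen and the C10 hydroxyl lie on the face opposite the C1 methyl, and the C4 hydroxyl lies on the methyl face. The fragile groups are the (Z)-2-methylbut-2-enoate (it isomerises to the tiglate), the trisubstituted epoxide next to a free hydroxyl (Payne migration, acid opening), and the C4 oxygen β to C6, which invites retro-aldol cleavage whenever C6 is a carbonyl and C4–OH is free. The real difficulty is the five-membered ring: the fully substituted carbinol C4, C5 and the quaternary C1 are contiguous, and C4 must be a single enantiomer although it carries no hydrogen. The key step uses the fact that C5 lies between C6, which can be carried as an ester, and the quaternary C1, which has no hydrogen to migrate, while the oxygen-bearing C4 is the fifth atom of the chain C5–C1–C2–C3–C4. A metal carbenoid at C5 can therefore insert into the C4–H bond of an easily made secondary silyl ether, closing ring C1–C5 and converting that carbinol into the tertiary one with retention.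

## Logic of the disconnections

Open-chain compounds keep the ring numbers of the target.

29 ⇒ 28. The C8–O and C9–O bonds are cut first, so the most fragile group is made last. The C10 hydroxyl of 28 can deliver oxygen to its own face, which reduces the epoxy alcohol to an alkene plus one carbinol. The forward step must ignore the electron-poor alkene of the ester and act only syn to C10–OH.

28 ⇒ 27 ⇒ 25 + 26. The two O–Si bonds and the C6–O acyl bond are cut. Acylating while C4 and C10 are capped leaves C6 as the only free hydroxyl, so no selectivity problem arises. The forward steps must esterify without Z-to-E isomerisation and must free a hindered tertiary silyl ether without harming the ester.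

25 ⇒ 24. The C6–C7 bond is cut. An allylsilane whose terminus C7 attacks a C6 aldehyde gives the C6 hydroxyl and puts the alkene exactly at C8=C9. The seven-membered ring is reduced to a cyclopentane with two side chains. The closure must be faster than loss of the β-silyloxy silane and must choose one aldehyde face.

24 ⇒ 23 ⇒ 22 ⇒ 21 ⇒ 17 + 18. After adjusting the C6 oxidation level and the C10 cap, the C9–C10 bond is cut. A chiral γ-silylallylborane made from 18 brings C7–C9, the C8 methyl and silicon in one step and sets C10 under reagent control. The forward step needs a defined reagent geometry and facial control on a hindered aldehyde.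

17 ⇒ 15. The C10 aldehyde is traced to an E-propenyl group (one C=C bond is formed in the retrosynthetic sense). The alkene is inert in the preceding steps and comes free of charge from the rearrangement that makes C1.

15 ⇒ 14. The C4–C5 bond is cut (key step). The hardest centre, C4, becomes an ordinary secondary silyl ether on an open chain, and the ring disappears. The forward step needs site selectivity for C4–H and retention. In 14 the propenyl group is E so that its methyl cannot reach the carbenoid, the C4 oxygen carries a silyl group with no C–H within reach, and C5 is not to be set by base equilibration, because an enolate at C5 could expel the C4 silyloxy group.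

14 ⇒ 12. The C5=N2 bond is cut. The diazo group is introduced on the ester by acyl activation and diazo transfer. The demand is C-acylation of an enolate next to a quaternary carbon.

12 ⇒ 9 + 10. The C1–C5 bond is cut as a [3,3] shift. A carbinol stereocentre is exchanged for the quaternary C1, and the ester and the E-propenyl group appear in the same step. The forward step demands a geometrically pure E alkene and a single carbinol configuration in 9.

9 ⇒ 8 ⇒ 6. The carbinol C–H bond is cut (reduction of 8), then the C1–methyl bond and the bond from C10 to the acetyl carbon are cut (syn carbometalation of the alkyne 6, then acylation). The two carbinols of 9 are set separately on purpose: with an E alkene, the allylic centre and C4 need opposite senses of one oxazaborolidine catalyst, and an isopropyl alkyl ketone would be poorly differentiated. Only the alkenyl methyl ketone 8 is therefore reduced asymmetrically.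

6 ⇒ 5 ⇒ 2 + 3, and 2 ⇒ 1. The O–Si bond and then the C2–C3 bond are cut (epoxide opening by the propargyl reagent from 3). C4 thus comes from a resolved terminal epoxide, which is more secure than an asymmetric reduction. The forward demand is attack at the unsubstituted epoxide carbon only.

## Other disconnections considered

Alternative 1: The cut runs through C1–C5 and C7–C8, so both rings come from an open chain in which only C4 is stereogenic. In the forward sense, triethylamine in trifluoroethanol would ionise an α-chloro ketone to the C5–C6–C7 oxyallyl cation, which adds to the tethered C1=C10–C9=C8 diene in a (4+3) sense to give the trans-fused ketone A1.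
- In its favour: two rings, two C–C bonds and the C1/C5 pair arise in one operation. On ring-forming step economy this is better than the chosen plan, which needs steps 8 and 14 for the same rings. The C6 carbonyl is also already in place.
- Against it here: the tertiary C4 carbinol must be made enantiopure on an open chain, which is harder than resolving the precursor of a secondary carbinol. This single centre, on a three-atom tether, must impose both the trans fusion and the diene face. It also sits next to the cationic C5, where loss of the silyloxy group competes.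
- Further against: A1 carries a C8 stereocentre that must later be erased, its alkene is at C9=C10 rather than C8=C9, and C6 is a ketone. Ketone reduction, alkene transposition to the C10 allylic alcohol and the epoxidation all still follow.
- Comparison: structurally A1 holds the whole carbon skeleton earlier than any compound of the chosen route (better), but with the seven-ring oxygen pattern still to be corrected (worse). Mechanistically a stepwise cationic cycloaddition with open ring-fusion selectivity stands against a concerted insertion with retention at the critical centre. The overall step count is probably similar.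

Alternative 2: The cut is C6–C7. BF3·OEt2 would activate the C6 aldehyde, the allylsilane terminus C7 would attack it, and silicon would leave from C9 to give the diol A2.
- In its favour: silicon fixes the alkene at C8=C9 and delivers the C6 carbinol, ready for a directed epoxidation. On the seven-ring closure it is the equal of the chosen plan, because step 14 is this very reaction. A2 has a free C4 hydroxyl, which spares the cleavage of a hindered tertiary silyl ether at the end; on that point it is better.
- Against it here: as a leading disconnection it leaves the C4/C5/C1 triad of the cyclopentane unsolved. A free C4 hydroxyl β to a Lewis-acid-bound C6 aldehyde risks retro-aldol cleavage and competitive binding.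
- Comparison: the two plans are complementary. Structurally this one addresses only the seven-membered ring. Mechanistically the face selectivity at C6 is substrate-controlled in both. Step economy is equal from the aldehyde onward. The chosen plan places the strategic weight on C4.

Alternative 3: The cuts are C6–C7 and C8–C9, with C7 and C8 supplied by isopropenyl acetate. Rh2(OAc)4 would turn a diazoketone into a C9 carbenoid that is captured by the C6 aldehyde oxygen, and the six-membered carbonyl ylide would add the enol acetate to give the oxygen-bridged adduct A3.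
- In its favour: it is convergent and installs C7, C8, the C8 methyl and the C8 oxygen in one step, and the aldehyde oxygen becomes the C6 oxygen. It uses the same inexpensive catalyst as the chosen key step (equal). It assembles the seven-ring carbons in fewer steps than steps 10–14 (better).
- Against it here: checking A3 against the target shows its ether bridge on the face of the C1 methyl. C6 is therefore R where the target has S, and the C9–O bond is also on the wrong face. The adduct that maps onto the target is the bridge epimer A4, which requires the dipolarophile to approach syn to the angular methyl, the more hindered face. Otherwise C6 must be inverted after the bridge is opened.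
- Further against: regiochemistry with a weakly polarised enol acetate is open, and the C9 carbenoid has ring C–H bonds within reach. After the cycloaddition the route still needs reductive C9–O cleavage, elimination of acetic acid to the C8=C9 enone, face-selective reduction of the C10 ketone and the epoxidation. Like Alternative 2, it presupposes the cyclopentane.
- Comparison: both plans rest on a dirhodium carbenoid, here in a cascade with an external partner (less control) against an intramolecular insertion. Ring formation is shorter, but the redox repairs and a possible C6 inversion make the total comparable or longer.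

Key step: step 8

Assumption: compounds 1, 3, 10, 18 and 26 and all reagents are purchased; stereochemical assignments rest on chair transition states for the Claisen, allylboration and allylsilane steps.

## Route

Step 1
Reactants: 1 rac-2-isopropyloxirane
Product: 2 (S)-2-isopropyloxirane
Conditions: (S,S)-(salen)Co(OAc) (0.5 mol%), H2O (0.55 equiv), neat, 0 °C → rt; distil
Reagents that add atoms: none
Why: Hydrolytic kinetic resolution of a terminal epoxide; the (S,S) cobalt salen acetate should hydrolyse the R epoxide much faster, so the S epoxide, which carries the future C4 configuration, remains and is distilled from the diol.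

Step 2
Reactants: 2 (S)-2-isopropyloxirane; 3 propargyl bromide
Product: 5 (R)-2-methylhept-6-yn-3-ol, via propargylmagnesium bromide 4 (not isolated)
Conditions: 3, Mg, HgCl2 (cat.), Et2O, 0 °C; then 2, −78 °C → rt; aq NH4Cl
Reagents that add atoms: propargyl bromide (3), C#CCBr
Why: Grignard opening of a terminal epoxide at its unsubstituted carbon (SN2); the propargyl/allenyl magnesium reagent delivers the propargyl chain and forms the C2–C3 bond without touching the C4 stereocentre.

Step 3
Reactants: 5 (R)-2-methylhept-6-yn-3-ol
Product: 6 (R)-tert-butyldimethyl[(2-methylhept-6-yn-3-yl)oxy]silane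
Conditions: TBSCl, imidazole, DMF, rt
Reagents that add atoms: tert-butyldimethylsilyl chloride, CC(C)(C)[Si](C)(C)Cl
Why: Standard silylation of a secondary alcohol; the tert-butyldimethylsilyl ether should survive the organoaluminium, borane, hot orthoester and amide-base steps and later activates the C4–H bond without offering a reachable C–H of its own.

Step 4
Reactants: 6 (R)-tert-butyldimethyl[(2-methylhept-6-yn-3-yl)oxy]silane
Product: 8 (3E,7R)-7-[(tert-butyldimethylsilyl)oxy]-4,8-dimethylnon-3-en-2-one, via alkenyldimethylalane 7 (not isolated)
Conditions: AlMe3 (2.5 equiv), Cp2ZrCl2 (0.25 equiv), CH2Cl2, 0 °C → rt; evaporate; AcCl, Pd(PPh3)4 (5 mol%), THF, 0 °C → rt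
Reagents that add atoms: trimethylaluminium, C[Al](C)C; acetyl chloride, CC(=O)Cl
Why: Zirconium-catalysed carboalumination (Negishi) adds methyl and aluminium syn across the terminal alkyne with methyl on the internal carbon, which fixes the E trisubstituted alkene; palladium-catalysed acylation of the alkenylalane by acetyl chloride proceeds with retention of geometry.

Step 5
Reactants: 8 (3E,7R)-7-[(tert-butyldimethylsilyl)oxy]-4,8-dimethylnon-3-en-2-one
Product: 9 (2S,3E,7R)-7-[(tert-butyldimethylsilyl)oxy]-4,8-dimethylnon-3-en-2-ol
Conditions: (R)-2-methyl-CBS-oxazaborolidine (0.2 equiv), catecholborane (1.8 equiv), toluene, −78 °C; aq NaOH wash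
Reagents that add atoms: none
Why: Corey–Bakshi–Shibata reduction; the alkenyl group acts as the large and methyl as the small substituent, so the R catalyst should give the S carbinol, and catecholborane at low temperature avoids hydroboration and 1,4-reduction.

Step 6
Reactants: 9 (2S,3E,7R)-7-[(tert-butyldimethylsilyl)oxy]-4,8-dimethylnon-3-en-2-ol; 10 triethyl orthoacetate
Product: 12 ethyl (3S,6R)-6-[(tert-butyldimethylsilyl)oxy]-3,7-dimethyl-3-[(1E)-prop-1-en-1-yl]octanoate, via mixed ketene acetal 11 (not isolated)
Conditions: 10 (6 equiv), EtCO2H (5 mol%), 140 °C, EtOH distilled off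
Reagents that add atoms: triethyl orthoacetate (10), CCOC(C)(OCC)OCC
Why: Johnson–Claisen rearrangement; the ketene acetal rearranges through a chair with the carbinol methyl equatorial, so the C–O bond is exchanged suprafacially for the C1–C5 bond, and the S carbinol on the E alkene should give the required quaternary C1 together with an E propenyl group.

Step 7
Reactants: 12 ethyl (3S,6R)-6-[(tert-butyldimethylsilyl)oxy]-3,7-dimethyl-3-[(1E)-prop-1-en-1-yl]octanoate
Product: 14 ethyl (3R,6R)-6-[(tert-butyldimethylsilyl)oxy]-2-diazo-3,7-dimethyl-3-[(1E)-prop-1-en-1-yl]octanoate, via trifluoroacetyl ester 13 (not isolated)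
Conditions: LiN(i-Pr)2, THF, −78 °C; CF3CO2CH2CF3, −78 °C; then MsN3, Et3N, H2O (1 equiv), MeCN, rt
Reagents that add atoms: methanesulfonyl azide, CS(=O)(=O)N=[N+]=[N-]; 2,2,2-trifluoroethyl trifluoroacetate, O=C(OCC(F)(F)F)C(F)(F)F (adds the trifluoroacetyl group of 13 only)
Why: Deacylative (Regitz-type) diazo transfer; the lithium enolate is C-trifluoroacetylated to activate C5, and azide transfer with loss of the trifluoroacetyl group as the N-acylsulfonamide gives the diazo ester, while the quaternary C1 cannot epimerise.

Step 8
Reactants: 14 ethyl (3R,6R)-6-[(tert-butyldimethylsilyl)oxy]-2-diazo-3,7-dimethyl-3-[(1E)-prop-1-en-1-yl]octanoate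
Product: 15 ethyl (1R,2R,5R)-2-[(tert-butyldimethylsilyl)oxy]-5-methyl-2-(propan-2-yl)-5-[(1E)-prop-1-en-1-yl]cyclopentane-1-carboxylate
Conditions: Rh2(OAc)4 (1 mol%), CH2Cl2 (0.01 M), rt, slow addition of 14
Reagents that add atoms: none
Why: Rh2(OAc)4 decomposes the diazo ester with loss of N2 to an electrophilic divalent-rhodium carbenoid at C5, which inserts into the C4–H bond in one concerted, asynchronous three-centre event. The closest known reaction type is the dirhodium tetracarboxylate-catalysed 1,5 C–H insertion of α-diazo esters to cyclopentanes, which is favoured at methine C–H bonds and at C–H bonds next to ether oxygen. Ring C1–C5 is closed by the new C4–C5 bond through a five-ring-forming (1,5) transition state in which C5, C1, C2, C3 and C4 take a chair-like arrangement with the metal outside the ring. C4 becomes fully substituted with retention, because the C–H bond is replaced from the front, so its configuration is that of the resolved epoxide 2. C5 is set in the same transition state, where the ester should lie trans to the isopropyl group, the larger C4 substituent; no base equilibration is planned, since an enolate at C5 could expel the C4 silyloxy group. C1 is a spectator whose configuration comes from step 6. The step needs site selectivity for C4–H: a 1,2-hydride shift is excluded by the quaternary C1, the E propenyl group holds its allylic methyl out of reach and addition to that alkene would give a strained bicyclobutane, the ethyl hydrogens are kept away by the s-trans ester conformation, and the hindered silyl ether offers neither an ylide path nor a reachable C–H. Slow addition at high dilution should suppress carbene dimerisation.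

Step 9
Reactants: 15 ethyl (1R,2R,5R)-2-[(tert-butyldimethylsilyl)oxy]-5-methyl-2-(propan-2-yl)-5-[(1E)-prop-1-en-1-yl]cyclopentane-1-carboxylate
Product: 17 ethyl (1R,2R,5S)-2-[(tert-butyldimethylsilyl)oxy]-5-formyl-5-methyl-2-(propan-2-yl)cyclopentane-1-carboxylate, via ozonide 16 (not isolated)
Conditions: O3, CH2Cl2, −78 °C; PPh3, −78 °C → rt
Reagents that add atoms: ozone, [O-][O+]=O
Why: Ozonolysis of the only alkene with reductive work-up; the C10 aldehyde sits on a quaternary carbon and cannot epimerise, and the tertiary silyl ether has no C–H next to oxygen for ozone to attack.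

Step 10
Reactants: 17 ethyl (1R,2R,5S)-2-[(tert-butyldimethylsilyl)oxy]-5-formyl-5-methyl-2-(propan-2-yl)cyclopentane-1-carboxylate; 18 trimethyl(2-methylallyl)silane
Product: 21 C10 β-hydroxy allylsilane (C10 S and C9 R; anti; side chain (1S,2R)-1-hydroxy-3-methyl-2-(trimethylsilyl)but-3-en-1-yl on C1), via γ-silylallylborane 19 (not isolated), via borinate ester 20 (not isolated)
Conditions: 18, s-BuLi, TMEDA, THF, −78 °C; (+)-Ipc2BOMe; BF3·OEt2, −78 °C; then 17, −78 °C; NaHCO3, 30% H2O2, 0 °C → rt
Reagents that add atoms: trimethyl(2-methylallyl)silane (18), C=C(C)C[Si](C)(C)C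
Why: Allylboration through a closed chair transition state; lithiated 18 is trapped by boron at the carbon remote from silicon, the E reagent (silicon trans to the boron-bearing carbon, reachable by reversible 1,3-boron shift) should give the anti β-hydroxysilane, and the isopinocampheyl groups from (−)-α-pinene should select the aldehyde face that gives the C10 configuration of the target; the new hydroxyl cannot lactonise because C10 and C6 are trans on the cyclopentane.

Step 11
Reactants: 21 C10 β-hydroxy allylsilane
Product: 22 C4,C10-bis(tert-butyldimethylsilyl) ether of 21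
Conditions: TBSOTf, 2,6-lutidine, CH2Cl2, −78 → 0 °C
Reagents that add atoms: tert-butyldimethylsilyl triflate, CC(C)(C)[Si](C)(C)OS(=O)(=O)C(F)(F)F
Why: Silyl triflate silylation of a hindered secondary alcohol under a non-nucleophilic base; capping the hydroxyl blocks base-induced Peterson elimination and makes the C10 oxygen a poor leaving group for the Lewis acid step.

Step 12
Reactants: 22 C4,C10-bis(tert-butyldimethylsilyl) ether of 21
Product: 23 C6 primary alcohol (ester of 22 reduced to CH2OH)
Conditions: i-Bu2AlH (3 equiv), CH2Cl2, −78 → 0 °C; aq potassium sodium tartrate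
Reagents that add atoms: none
Why: Hydride reduction of the ester to the primary alcohol; the silyl ethers and the allylsilane are inert to the aluminium hydride, and full reduction avoids an uncertain partial reduction of a hindered ester.

Step 13
Reactants: 23 C6 primary alcohol
Product: 24 C6 aldehyde
Conditions: Dess–Martin periodinane, NaHCO3, CH2Cl2, 0 °C → rt
Reagents that add atoms: none
Why: Dess–Martin oxidation under buffered, non-basic conditions gives the aldehyde without enolising C5, which carries a β-silyloxy group.

Step 14
Reactants: 24 C6 aldehyde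
Product: 25 (1S,4R,5S,6S,10R)-4,10-bis[(tert-butyldimethylsilyl)oxy]dauc-8-en-6-ol
Conditions: BF3·OEt2 (1.5 equiv), CH2Cl2 (0.005 M), −78 °C; aq NaHCO3
Reagents that add atoms: none
Why: Intramolecular Hosomi–Sakurai reaction; the activated aldehyde is attacked by the alkene terminus C7 anti to the C9–Si bond and silicon leaves, so the double bond moves to C8=C9 and the seven-membered ring closes. In the chair-like transition state the bound aldehyde oxygen should turn away from C4 and C1 (over C5–H), which gives the C6 hydroxyl cis to H5 as in the target; the C9 configuration from step 10 holds silicon anti to the incoming carbonyl and gauche to the C10 oxygen, so the anti-elimination geometry is not met.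

Step 15
Reactants: 25 (1S,4R,5S,6S,10R)-4,10-bis[(tert-butyldimethylsilyl)oxy]dauc-8-en-6-ol; 26 angelic acid
Product: 27 (1S,4R,5S,6S,10R)-4,10-bis[(tert-butyldimethylsilyl)oxy]dauc-8-en-6-yl (Z)-2-methylbut-2-enoate
Conditions: 26, 2,4,6-Cl3C6H2COCl, Et3N, toluene, rt; then 25, 80 °C
Reagents that add atoms: angelic acid (26), C/C=C(/C)C(=O)O
Why: Yamaguchi-type esterification through the mixed anhydride of angelic acid, run without a nucleophilic catalyst so that the Z acid should not isomerise to the tiglate; C6–OH is the only free hydroxyl.

Step 16
Reactants: 27 (1S,4R,5S,6S,10R)-4,10-bis[(tert-butyldimethylsilyl)oxy]dauc-8-en-6-yl (Z)-2-methylbut-2-enoate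
Product: 28 (1S,4R,5S,6S,10R)-4,10-dihydroxydauc-8-en-6-yl (Z)-2-methylbut-2-enoate
Conditions: HF·pyridine, pyridine, THF, 0 °C → rt
Reagents that add atoms: none
Why: Fluoride cleavage of both silyl ethers under buffered acidic conditions that should leave the ester and its Z alkene alone; it is done before the epoxide exists, so the forcing needed for the tertiary C4 ether cannot open it.

Step 17
Reactants: 28 (1S,4R,5S,6S,10R)-4,10-dihydroxydauc-8-en-6-yl (Z)-2-methylbut-2-enoate
Product: 29 target
Conditions: VO(acac)2 (5 mol%), t-BuOOH (1.5 equiv), CH2Cl2, 0 °C → rt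
Reagents that add atoms: tert-butyl hydroperoxide, CC(C)(C)OO
Why: Vanadium-catalysed hydroxyl-directed epoxidation; the C10 allylic alkoxide binds the metal peroxide and oxygen should be delivered to the C8=C9 face syn to that hydroxyl, while the electron-poor angelate alkene is not attacked, which sets C8 and C9 and completes the target.

## Compound list

1 | rac-2-isopropyloxirane (3-methyl-1,2-epoxybutane) | CC(C)C1CO1 | starting material
2 | (S)-2-isopropyloxirane | CC(C)[C@H]1CO1 | intermediate
3 | propargyl bromide | C#CCBr | starting material
4 | propargylmagnesium bromide | C#CC[Mg]Br | intermediate (not isolated)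
5 | (R)-2-methylhept-6-yn-3-ol | C#CCC[C@@H](O)C(C)C | intermediate
6 | (R)-tert-butyldimethyl[(2-methylhept-6-yn-3-yl)oxy]silane | C#CCC[C@@H](O[Si](C)(C)C(C)(C)C)C(C)C | intermediate
7 | (E)-alkenyldimethylalane from 6 (Al cis to the new methyl) | C[Al](C)/C=C(\C)CC[C@@H](O[Si](C)(C)C(C)(C)C)C(C)C | intermediate (not isolated)
8 | (3E,7R)-7-[(tert-butyldimethylsilyl)oxy]-4,8-dimethylnon-3-en-2-one | CC(=O)/C=C(\C)CC[C@@H](O[Si](C)(C)C(C)(C)C)C(C)C | intermediate
9 | (2S,3E,7R)-7-[(tert-butyldimethylsilyl)oxy]-4,8-dimethylnon-3-en-2-ol | C[C@H](O)/C=C(\C)CC[C@@H](O[Si](C)(C)C(C)(C)C)C(C)C | intermediate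
10 | triethyl orthoacetate | CCOC(C)(OCC)OCC | starting material
11 | mixed ketene acetal of 9 (1-ethoxyvinyl ether) | C=C(OCC)O[C@@H](C)/C=C(\C)CC[C@@H](O[Si](C)(C)C(C)(C)C)C(C)C | intermediate (not isolated)
12 | ethyl (3S,6R)-6-[(tert-butyldimethylsilyl)oxy]-3,7-dimethyl-3-[(1E)-prop-1-en-1-yl]octanoate | CCOC(=O)C[C@@](C)(/C=C/C)CC[C@@H](O[Si](C)(C)C(C)(C)C)C(C)C | intermediate
13 | 2-trifluoroacetyl derivative of 12 (C2 epimers) | CCOC(=O)C(C(=O)C(F)(F)F)[C@@](C)(/C=C/C)CC[C@@H](O[Si](C)(C)C(C)(C)C)C(C)C | intermediate (not isolated)
14 | ethyl (3R,6R)-6-[(tert-butyldimethylsilyl)oxy]-2-diazo-3,7-dimethyl-3-[(1E)-prop-1-en-1-yl]octanoate | CCOC(=O)C(=[N+]=[N-])[C@@](C)(/C=C/C)CC[C@@H](O[Si](C)(C)C(C)(C)C)C(C)C | intermediate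
15 | ethyl (1R,2R,5R)-2-[(tert-butyldimethylsilyl)oxy]-5-methyl-2-(propan-2-yl)-5-[(1E)-prop-1-en-1-yl]cyclopentane-1-carboxylate | CCOC(=O)[C@H]1[C@](O[Si](C)(C)C(C)(C)C)(C(C)C)CC[C@]1(C)/C=C/C | intermediate
16 | ozonide (5-methyl-1,2,4-trioxolan-3-yl in place of propenyl) | CCOC(=O)[C@H]1[C@](O[Si](C)(C)C(C)(C)C)(C(C)C)CC[C@]1(C)C2OOC(C)O2 | intermediate (not isolated)
17 | ethyl (1R,2R,5S)-2-[(tert-butyldimethylsilyl)oxy]-5-formyl-5-methyl-2-(propan-2-yl)cyclopentane-1-carboxylate | CCOC(=O)[C@H]1[C@](O[Si](C)(C)C(C)(C)C)(C(C)C)CC[C@]1(C)C=O | intermediate
18 | trimethyl(2-methylallyl)silane | C=C(C)C[Si](C)(C)C | starting material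
19 | (E)-[2-methyl-3-(trimethylsilyl)prop-2-en-1-yl]bis(isopinocampheyl)borane, from (−)-α-pinene | C[Si](C)(C)/C=C(\C)CB([C@H]1C[C@H]2C[C@@H]([C@@H]1C)C2(C)C)[C@H]1C[C@H]2C[C@@H]([C@@H]1C)C2(C)C | intermediate (not isolated)
20 | bis(isopinocampheyl)borinate ester of 21 | CCOC(=O)[C@H]1[C@](O[Si](C)(C)C(C)(C)C)(C(C)C)CC[C@]1(C)[C@H](OB([C@H]2C[C@H]3C[C@@H]([C@@H]2C)C3(C)C)[C@H]2C[C@H]3C[C@@H]([C@@H]2C)C3(C)C)[C@H]([Si](C)(C)C)C(C)=C | intermediate (not isolated)
21 | ethyl ester with the (1S,2R)-1-hydroxy-3-methyl-2-(trimethylsilyl)but-3-en-1-yl chain on C1 (anti) | CCOC(=O)[C@H]1[C@](O[Si](C)(C)C(C)(C)C)(C(C)C)CC[C@]1(C)[C@H](O)[C@H]([Si](C)(C)C)C(C)=C | intermediate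
22 | C10 tert-butyldimethylsilyl ether of 21 | CCOC(=O)[C@H]1[C@](O[Si](C)(C)C(C)(C)C)(C(C)C)CC[C@]1(C)[C@H](O[Si](C)(C)C(C)(C)C)[C@H]([Si](C)(C)C)C(C)=C | intermediate
23 | C6 primary alcohol from 22 | OC[C@H]1[C@](O[Si](C)(C)C(C)(C)C)(C(C)C)CC[C@]1(C)[C@H](O[Si](C)(C)C(C)(C)C)[C@H]([Si](C)(C)C)C(C)=C | intermediate
24 | C6 aldehyde from 23 | O=C[C@H]1[C@](O[Si](C)(C)C(C)(C)C)(C(C)C)CC[C@]1(C)[C@H](O[Si](C)(C)C(C)(C)C)[C@H]([Si](C)(C)C)C(C)=C | intermediate
25 | (1S,4R,5S,6S,10R)-4,10-bis[(tert-butyldimethylsilyl)oxy]dauc-8-en-6-ol | O[C@H]1CC(C)=C[C@@H](O[Si](C)(C)C(C)(C)C)[C@@]2(C)CC[C@@](O[Si](C)(C)C(C)(C)C)(C(C)C)[C@H]12 | intermediate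
26 | angelic acid ((Z)-2-methylbut-2-enoic acid) | C/C=C(/C)C(=O)O | starting material
27 | C6 angelate of 25 | C/C=C(/C)C(=O)O[C@H]1CC(C)=C[C@@H](O[Si](C)(C)C(C)(C)C)[C@@]2(C)CC[C@@](O[Si](C)(C)C(C)(C)C)(C(C)C)[C@H]12 | intermediate
28 | (1S,4R,5S,6S,10R)-4,10-dihydroxydauc-8-en-6-yl angelate | C/C=C(/C)C(=O)O[C@H]1CC(C)=C[C@@H](O)[C@@]2(C)CC[C@@](O)(C(C)C)[C@H]12 | intermediate
29 | target | C/C=C(/C)C(=O)O[C@H]1C[C@@]2(C)O[C@H]2[C@@H](O)[C@@]2(C)CC[C@@](O)(C(C)C)[C@H]12 | target

## Step count and risk

Total: 17 steps. Longest linear sequence: 17 steps (1 to 29); all building blocks enter this single line.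

Least certain steps:

- **Step 8 (key step).** The carbenoid may add to the propenyl double bond (bicyclobutane formation). It may abstract hydride from C4 to a zwitterion that recloses without stereochemical fidelity or transfers silicon. It may dimerise because the C4 methine is crowded. Fallback, setting out from 12: silyl ketene acetal formation and bromination (LiN(i-Pr)2, Me3SiCl; NBS) give the α-bromo ester F1. HF·pyridine frees the C4 alcohol as the bromo alcohol F2. Dess–Martin oxidation gives the bromo ketone F3. A SmI2-mediated intramolecular Reformatsky reaction (THF, −78 °C) closes the C4–C5 bond to the hydroxy ester F4. TBSOTf/2,6-lutidine returns to the route at 15. In this fallback C4 and C5 are set by a chelated transition state relative to C1, not by retention.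

- **Step 10.** Control of the reagent geometry may be incomplete, which would give the syn adduct. Double stereodifferentiation with the hindered α-quaternary aldehyde may be mismatched. Peterson elimination may occur during the oxidative work-up. Fallback, setting out from 17 and replacing the allylsilane closure by ring-closing metathesis: vinylmagnesium bromide adds to C10 to give the vinyl carbinol F5 (substrate-controlled). Silylation gives the silyl ether F6. i-Bu2AlH reduction gives the primary alcohol F7. Dess–Martin oxidation gives the aldehyde F8. Methallylboration with (−)-Ipc2B(2-methylallyl) gives the homoallylic alcohol F9. Ring-closing metathesis with second-generation Hoveyda–Grubbs catalyst forms C8=C9 and returns to the route at 25.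

- **Step 14.** Silicon and the C10 silyloxy group may be lost (elimination to a diene) before the C–C bond forms, and facial selectivity at the aldehyde may be poor. Fallback, setting out from 24 after closure: if the C6-epimeric alcohol F10 predominates, Dess–Martin oxidation gives the C6 ketone F11. Reduction under thermodynamic control (SmI2, i-PrOH, THF) should favour the equatorial C6 alcohol and returns to the route at 25.

- **Step 16.** Cleavage of the tertiary C4 silyl ether may be incomplete, or the allylic C10 position may ionise under forcing acidic fluoride. Fallback, setting out from 25: global desilylation with Bu4NF (THF, 60 °C), where no sensitive group is yet present, gives the triol F12. VO(acac)2/t-BuOOH gives the epoxy triol F13. Mixed-anhydride angeloylation of the C6 hydroxyl, which is less hindered than C10–OH, returns to the route at 29.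

- **Step 7.** C-acylation of the enolate next to the quaternary C1 may be sluggish or incomplete, which would stop the diazo transfer. Fallback, setting out from 12: enolate hydroxylation (KN(SiMe3)2, Davis oxaziridine) gives the α-hydroxy ester F14. Dess–Martin oxidation gives the α-keto ester F15. Condensation with tosylhydrazide gives the tosylhydrazone F16. Base-induced Bamford–Stevens elimination (Et3N, CH2Cl2) returns to the route at 14.

- **Step 4.** Methyl transfer may compete, or alkene geometry may erode, during the acylation of the alkenylalane. Fallback, setting out from 6: the same carboalumination quenched with I2 gives the vinyl iodide F17. Halogen–lithium exchange (t-BuLi, −78 °C) and addition to N-methoxy-N-methylacetamide return to the route at 8.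

## Further compounds

F1 | step 8 | ethyl 2-bromo ester from 12 (C2 epimers) | CCOC(=O)C(Br)[C@@](C)(/C=C/C)CC[C@@H](O[Si](C)(C)C(C)(C)C)C(C)C
F2 | step 8 | ethyl 2-bromo-6-hydroxy ester | CCOC(=O)C(Br)[C@@](C)(/C=C/C)CC[C@@H](O)C(C)C
F3 | step 8 | ethyl 2-bromo-6-oxo ester | CCOC(=O)C(Br)[C@@](C)(/C=C/C)CCC(=O)C(C)C
F4 | step 8 | ethyl 2-hydroxy-5-methyl-2-(propan-2-yl)-5-[(1E)-prop-1-en-1-yl]cyclopentane-1-carboxylate (configuration of 15) | CCOC(=O)[C@H]1[C@](O)(C(C)C)CC[C@]1(C)/C=C/C
F5 | step 10 | C10 vinyl carbinol from 17 | CCOC(=O)[C@H]1[C@](O[Si](C)(C)C(C)(C)C)(C(C)C)CC[C@]1(C)[C@H](O)C=C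
F6 | step 10 | C10 tert-butyldimethylsilyl ether of F5 | CCOC(=O)[C@H]1[C@](O[Si](C)(C)C(C)(C)C)(C(C)C)CC[C@]1(C)[C@H](O[Si](C)(C)C(C)(C)C)C=C
F7 | step 10 | C6 primary alcohol from F6 | OC[C@H]1[C@](O[Si](C)(C)C(C)(C)C)(C(C)C)CC[C@]1(C)[C@H](O[Si](C)(C)C(C)(C)C)C=C
F8 | step 10 | C6 aldehyde from F7 | O=C[C@H]1[C@](O[Si](C)(C)C(C)(C)C)(C(C)C)CC[C@]1(C)[C@H](O[Si](C)(C)C(C)(C)C)C=C
F9 | step 10 | C6 methallyl carbinol (diene for metathesis) | C=C(C)C[C@H](O)[C@H]1[C@](O[Si](C)(C)C(C)(C)C)(C(C)C)CC[C@]1(C)[C@H](O[Si](C)(C)C(C)(C)C)C=C
F10 | step 14 | C6 epimer of 25 | O[C@@H]1CC(C)=C[C@@H](O[Si](C)(C)C(C)(C)C)[C@@]2(C)CC[C@@](O[Si](C)(C)C(C)(C)C)(C(C)C)[C@H]12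
F11 | step 14 | 4,10-bis[(tert-butyldimethylsilyl)oxy]dauc-8-en-6-one | O=C1CC(C)=C[C@@H](O[Si](C)(C)C(C)(C)C)[C@@]2(C)CC[C@@](O[Si](C)(C)C(C)(C)C)(C(C)C)[C@H]12
F12 | step 16 | dauc-8-ene-4,6,10-triol | O[C@H]1CC(C)=C[C@@H](O)[C@@]2(C)CC[C@@](O)(C(C)C)[C@H]12
F13 | step 16 | 8,9-epoxydaucane-4,6,10-triol | O[C@H]1C[C@@]2(C)O[C@H]2[C@@H](O)[C@@]2(C)CC[C@@](O)(C(C)C)[C@H]12
F14 | step 7 | ethyl 2-hydroxy ester from 12 (C2 epimers) | CCOC(=O)C(O)[C@@](C)(/C=C/C)CC[C@@H](O[Si](C)(C)C(C)(C)C)C(C)C
F15 | step 7 | ethyl 2-oxo ester | CCOC(=O)C(=O)[C@@](C)(/C=C/C)CC[C@@H](O[Si](C)(C)C(C)(C)C)C(C)C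
F16 | step 7 | tosylhydrazone of F15 | CCOC(=O)C(=NNS(=O)(=O)c1ccc(C)cc1)[C@@](C)(/C=C/C)CC[C@@H](O[Si](C)(C)C(C)(C)C)C(C)C
F17 | step 4 | (E)-vinyl iodide from 6 | I/C=C(\C)CC[C@@H](O[Si](C)(C)C(C)(C)C)C(C)C
A1 | alternative 1 | trans-fused C6 ketone with C9=C10 alkene and C4 triethylsilyl ether | O=C1C[C@H](C)C=C[C@@]2(C)CC[C@@](O[Si](CC)(CC)CC)(C(C)C)[C@H]12
A2 | alternative 2 | dauc-8-ene-4,6-diol C10 tert-butyldimethylsilyl ether | O[C@H]1CC(C)=C[C@@H](O[Si](C)(C)C(C)(C)C)[C@@]2(C)CC[C@@](O)(C(C)C)[C@H]12
A3 | alternative 3 | oxygen-bridged cycloadduct with the bridge on the C1-methyl face (C6 R) | O1[C@@H]2C[C@](C)(OC(C)=O)[C@H]1C(=O)[C@@]3(C)CC[C@@](O[Si](CC)(CC)CC)(C(C)C)[C@H]23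
A4 | alternative 3 | bridge epimer of A3 with C6 as in the target (C6 S) | O1[C@H]2C[C@@](C)(OC(C)=O)[C@@H]1C(=O)[C@@]3(C)CC[C@@](O[Si](CC)(CC)CC)(C(C)C)[C@H]23
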